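**Plan**

1. Cuts (eunicellane numbering: C1/C10 are shared by the cyclohexane and the tetrahydrofuran, C2/C9 are the tetrahydrofuran ether carbons, C3–C8 the bridge, C11 the ester-bearing ring carbon): both esters, C6–C7 of the nine-membered ether ring (B-alkyl Suzuki), C4–C5 (vinyl addition) and the C3–O bond of the oxepane (epoxide opening by the C16 hydroxyl).
2. The remaining cis-fused tetrahydrofuran/cyclohexanone is traced back by a retro-Tiffeneau–Demjanov shift: C1 returns from C10 to C11, which turns the cyclohexanone into a cyclopentanol and the tetrahydrofuran into a tetrahydropyran carrying an amine on C10.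
3. Enabling feature: C11 carries oxygen and is flanked by C10, the carbon common to the cyclohexane and the tetrahydrofuran, giving the β-alkoxy ketone array O–C9–C10–C11(=O). A nitro group builds C10–C11 (Henry reaction) and is the temporary helper; it leaves as N2.
4. Forward order of rings: cyclopentanone (from cyclopentenone) → tetrahydropyran (oxa-Michael/Henry) → cyclohexanone and tetrahydrofuran in one ring expansion/ring contraction → oxepane → nine-membered ether ring.
5. Stereochemistry: C14 by catalyst-controlled conjugate addition; C1/C2 by anti-aldol trapping; C3 by hydroxyl-directed epoxidation, then inversion; C9/C10 by equilibration to the all-equatorial tetrahydropyran, then invertive migration; C12/C11 by convex-face protonation and hydride addition; C15 by hydroboration; C4 by chelation control; C2' from (R)-2-hydroxyoctanoic acid.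

Key step: step 7

Remark (numbering): C7 bears the exocyclic methylene C19; C11–C14 are the other cyclohexane carbons; C15–C17 form the branch on C14, with C16 the oxepane CH2.
Remark (assumptions): ethyl (2-methyl-1,3-dioxolan-2-yl)acetate and (R)-2-hydroxyoctanoic acid are taken as commercial. The carbinol centre C11 of 14–16 is destroyed in step 7, so its configuration (drawn cis-fused) is immaterial.

**Route**

Step 1
Reactants: 1 ethyl (2-methyl-1,3-dioxolan-2-yl)acetate
Product: 2 (2-methyl-1,3-dioxolan-2-yl)acetaldehyde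
Conditions: i-Bu2AlH (1.05 equiv), CH2Cl2, −78 °C; aq. potassium sodium tartrate
Reagents that add atoms: none
Why: Partial ester reduction with i-Bu2AlH stops at the aldehyde because the tetrahedral aluminium hemiacetal survives at −78 °C; the ketal masks the future C7 carbonyl.

Step 2
Reactants: 2 (2-methyl-1,3-dioxolan-2-yl)acetaldehyde; 3 nitromethane
Product: 6 (E)-2-methyl-2-(3-nitroprop-2-en-1-yl)-1,3-dioxolane, via nitro alcohol 4 (not isolated), via mesylate 5 (not isolated)
Conditions: KOt-Bu (5 mol %), THF/t-BuOH, 0 °C; then MsCl, Et3N, CH2Cl2, −20 → 0 °C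
Reagents that add atoms: none
Why: Henry (nitroaldol) addition followed by E1cB elimination of the mesylate should give the conjugated nitroalkene in its favoured E geometry.

Step 3
Reactants: 7 cyclopent-2-en-1-one; 8 isopropenylmagnesium bromide; 9 methacrolein
Product: 11 (2S,3S)-2-[(R)-1-hydroxy-2-methylprop-2-en-1-yl]-3-(prop-1-en-2-yl)cyclopentan-1-one, via magnesium enolate 10 (not isolated)
Conditions: CuBr·SMe2 (5 mol %), Josiphos-type ferrocenyl diphosphine (6 mol %, the enantiomer that gives the 3S adduct), t-BuOMe, −78 °C; then 9, −78 °C; aq. NH4Cl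
Reagents that add atoms: none
Why: Copper-catalysed asymmetric conjugate addition sets C14 under catalyst control, and aldol trapping of the regiodefined (E)-enolate anti to the new substituent through a chair Zimmerman–Traxler transition state should give the 2,3-trans, anti aldol (C1 and C2).

Step 4
Reactants: 11 (2S,3S)-2-[(R)-1-hydroxy-2-methylprop-2-en-1-yl]-3-(prop-1-en-2-yl)cyclopentan-1-one
Product: 12 (2S,3S)-2-{(R)-hydroxy[(S)-2-methyloxiran-2-yl]methyl}-3-(prop-1-en-2-yl)cyclopentan-1-one
Conditions: VO(acac)2 (3 mol %), t-BuOOH (1.5 equiv), CH2Cl2, 0 °C → rt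
Reagents that add atoms: tert-butyl hydroperoxide, CC(C)(C)OO
Why: Hydroxyl-directed vanadium-catalysed epoxidation acts only on the allylic alkene (the ring isopropenyl group has no directing hydroxyl) and, for a 2-substituted secondary allylic alcohol, should give the erythro epoxy alcohol, which fixes C3.

Step 5
Reactants: 12 (2S,3S)-2-{(R)-hydroxy[(S)-2-methyloxiran-2-yl]methyl}-3-(prop-1-en-2-yl)cyclopentan-1-one; 6 (E)-2-methyl-2-(3-nitroprop-2-en-1-yl)-1,3-dioxolane
Product: 14 all-equatorial nitro alcohol (3-nitrotetrahydropyran-4-ol cis-fused to the cyclopentane), via open-chain nitro ether 13 (not isolated)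
Conditions: LiN(SiMe3)2 (1.0 equiv), THF, −78 °C; then 6, −78 → −20 °C; AcOH; then Et3N (0.2 equiv), CH2Cl2, rt
Reagents that add atoms: none
Why: Oxa-Michael addition of the lithium alkoxide to the nitroalkene, then intramolecular Henry addition of the nitronate to the ketone (6-exo-trig), builds the tetrahydropyran; C9 and C10 are reversible (retro-oxa-Michael, nitronate epimerization) and should settle with the C9 side chain and the nitro group equatorial.

Step 6
Reactants: 14 all-equatorial nitro alcohol
Product: 15 amino alcohol (equatorial C10 amine, tertiary C11 alcohol)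
Conditions: Zn dust, HCO2NH4, MeOH, rt
Reagents that add atoms: none
Why: Zinc/formate reduction of the aliphatic nitro group to the primary amine runs near neutral pH and should spare the epoxide, the ketal and the alkene; no stereocentre is touched.

Step 7
Reactants: 15 amino alcohol
Product: 17 cis-fused hexahydroisobenzofuran-4-one (C11 ketone; C2 carries the (S)-2-methyloxiranyl group, C9 the ketal side chain, C14 the isopropenyl group), via diazonium ion 16 (not isolated)
Conditions: NaNO2, AcOH/NaOAc buffer (pH 4), H2O/THF, 0 °C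
Reagents that add atoms: none
Why: Nitrosation gives the C10 diazonium ion 16, and loss of N2 is concerted with a 1,2-shift of the ring carbon C1 from the carbinol carbon C11 to C10 (Tiffeneau–Demjanov rearrangement, a semipinacol shift), so that C11 becomes the ketone. The closest known reactions are the deaminative ring contraction of trans-2-aminocyclohexanols and the ring expansion of 1-(aminomethyl)cycloalkanols. Both rings are closed by this one suprafacial 1,2-alkyl shift rather than by a nucleophile–electrophile cyclization: the six-membered ring O–C2–C1–C11–C10–C9 contracts to the tetrahydrofuran O–C2–C1–C10–C9, and insertion of C10 between C11 and C1 expands the cyclopentane to the cyclohexanone. The only new stereocentre, C10, is formed with inversion because C1 enters anti to the departing N2; C1 migrates with retention and C2, C9 and C14 are untouched. The step needs migration of C1 rather than of C12, of the ring oxygen or of hydride; this is secured by the equatorial C10–N bond of the all-equatorial chair, which is antiperiplanar only to the endocyclic C11–C1 and C9–O bonds, and of these only the C1 shift is driven by the hydroxyl group on C11.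

Step 8
Reactants: 17 cis-fused hexahydroisobenzofuran-4-one
Product: 20 C12-methylene ketone (exocyclic enone), via Mannich base 18 (not isolated), via trimethylammonium iodide 19 (not isolated)
Conditions: LiN(SiMe3)2, THF, −78 °C; CH2=NMe2+ I−, −78 °C → rt; MeI, rt; DBU, CH2Cl2, rt
Reagents that add atoms: N,N-dimethylmethyleneiminium iodide (Eschenmoser's salt), C=[N+](C)C.[I-]
Why: Kinetic deprotonation should occur at the C12 methylene rather than at the ring-fusion methine C10, and Mannich reaction, quaternization and E1cB elimination then give the α-methylene ketone.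

Step 9
Reactants: 20 C12-methylene ketone
Product: 23 C11 alcohol with C12 methyl (hydroxyl and methyl cis, both on the face of the C10–C9 bond), via lithium enolate 21 (not isolated), via C12-methyl ketone 22 (not isolated)
Conditions: LiBH(s-Bu)3 (1.1 equiv), THF, −78 °C; 2,6-di-tert-butylphenol (1.2 equiv), −78 °C; then NaBH4, MeOH, −78 → −30 °C
Reagents that add atoms: none
Why: Conjugate reduction gives the C11–C12 enolate regiospecifically, kinetic C-protonation by the hindered phenol from the convex face (anti to the C10–C9 bond) should place the methyl group on the concave face, and hydride then adds to the ketone from the same convex face before the epimerizable ketone is isolated.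

Step 10
Reactants: 24 (R)-2-hydroxyoctanoic acid
Product: 26 (R)-2-[(tert-butyldimethylsilyl)oxy]octanoic acid, via bis-silyl derivative 25 (not isolated)
Conditions: TBSCl (2.5 equiv), imidazole, DMF, rt; then K2CO3, MeOH/THF/H2O, rt; KHSO4 to pH 4
Reagents that add atoms: tert-butyldimethylsilyl chloride, CC(C)(C)[Si](C)(C)Cl
Why: Silylation of hydroxyl and carboxyl groups followed by selective hydrolysis of the labile silyl ester gives the O-protected acid; the stereocentre comes from the starting material.

Step 11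
Reactants: 23 C11 alcohol with C12 methyl; 26 (R)-2-[(tert-butyldimethylsilyl)oxy]octanoic acid
Product: 27 C11 ester of 23 with the silyl-protected acid
Conditions: EDC·HCl, DMAP, CH2Cl2, 0 °C → rt
Reagents that add atoms: none
Why: Carbodiimide (Steglich) esterification of the only free hydroxyl installs the side chain and blocks the C11 oxygen so that it cannot open the epoxide in step 13.

Step 12
Reactants: 27 C11 ester
Product: 29 primary alcohol at C16 (new centre C15), via alkylborane 28 (not isolated)
Conditions: 9-BBN (1.5 equiv), THF, 0 °C → rt; then H2O2, pH 7 buffer (NaH2PO4/Na2HPO4), 0 °C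
Reagents that add atoms: hydrogen peroxide, OO
Why: Anti-Markovnikov hydroboration–oxidation of the only alkene; with H14 eclipsing the double bond, the borane should add anti to the more substituted ring carbon C1, which sets C15 (1,2-induction through minimized allylic strain).

Step 13
Reactants: 29 primary alcohol at C16
Product: 30 oxepane with a hydroxymethyl group (C4) on C3
Conditions: CSA (10 mol %), CH2Cl2, 0 °C
Reagents that add atoms: none
Why: Acid-catalysed intramolecular epoxide opening (7-exo-tet) by the primary alcohol at the tertiary carbon C3, with inversion, closes the oxepane, sets the C3 ether centre and frees the C4 hydroxyl.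

Step 14
Reactants: 30 oxepane with a hydroxymethyl group on C3
Product: 31 C4 aldehyde
Conditions: Dess–Martin periodinane, NaHCO3, CH2Cl2, rt
Reagents that add atoms: none
Why: Dess–Martin oxidation of the primary alcohol gives a non-enolizable α-alkoxy aldehyde.

Step 15
Reactants: 31 C4 aldehyde; 32 vinylmagnesium bromide
Product: 33 C4 allylic alcohol
Conditions: MgBr2·OEt2 (2 equiv), CH2Cl2, −78 °C; then 32 (1.5 equiv, THF), −78 °C; aq. NH4Cl
Reagents that add atoms: none
Why: Chelation-controlled (Cram chelate) Grignard addition: magnesium bridges the aldehyde and the oxepane oxygen on C3 and the vinyl group enters from the methyl side, which should set C4; at −78 °C the hindered ester should not react.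

Step 16
Reactants: 33 C4 allylic alcohol
Product: 34 C4 acetate
Conditions: Ac2O, DMAP, pyridine, rt
Reagents that add atoms: acetic anhydride, CC(=O)OC(C)=O
Why: DMAP-catalysed acetylation of the only free hydroxyl group.

Step 17
Reactants: 34 C4 acetate
Product: 35 C7 methyl ketone
Conditions: PPTS (0.3 equiv), acetone/H2O (10:1), 50 °C
Reagents that add atoms: water, O
Why: Mild acid-catalysed ketal hydrolysis unveils the C7 ketone while the silyl ether, both esters and the allylic acetate should stay intact.

Step 18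
Reactants: 35 C7 methyl ketone
Product: 36 enol triflate (2-triflyloxy-1-alkene at C7)
Conditions: KN(SiMe3)2 (1.1 equiv), THF, −78 °C; then N-(5-chloro-2-pyridyl)bis(trifluoromethanesulfonimide), −78 °C
Reagents that add atoms: N-(5-chloro-2-pyridyl)bis(trifluoromethanesulfonimide), O=S(=O)(N(c1ccc(Cl)cn1)S(=O)(=O)C(F)(F)F)C(F)(F)F
Why: Kinetic deprotonation of the methyl ketone at the methyl group and O-sulfonylation of the enolate (enol triflate formation) give the electrophile for ring closure.

Step 19
Reactants: 36 enol triflate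
Product: 38 silyl-protected tetracycle with the C7 exocyclic methylene, via alkylborane 37 (not isolated)
Conditions: 9-BBN (1.3 equiv), THF, 0 °C → rt; then slow addition to Pd(dppf)Cl2 (15 mol %), AsPh3, Cs2CO3, DMF/THF/H2O, 50 °C, final 0.002 M
Reagents that add atoms: none
Why: Hydroboration of the monosubstituted alkene (the enol triflate is inert) and intramolecular B-alkyl Suzuki–Miyaura coupling forge C6–C7, close the nine-membered ether ring across the cis-2,5-disubstituted tetrahydrofuran and leave the exocyclic methylene in place.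

Step 20
Reactants: 38 silyl-protected tetracycle
Product: 39 target
Conditions: HF·pyridine, pyridine, THF, 0 °C → rt
Reagents that add atoms: none
Why: Fluoride-mediated cleavage of the secondary silyl ether should leave both esters and the alkene untouched.

**Compound list**

1 | ethyl (2-methyl-1,3-dioxolan-2-yl)acetate | CCOC(=O)CC1(C)OCCO1 | starting material
2 | (2-methyl-1,3-dioxolan-2-yl)acetaldehyde | O=CCC1(C)OCCO1 | intermediate
3 | nitromethane | C[N+](=O)[O-] | starting material
4 | 1-(2-methyl-1,3-dioxolan-2-yl)-3-nitropropan-2-ol (racemic nitro alcohol) | OC(CC1(C)OCCO1)C[N+](=O)[O-] | intermediate (not isolated)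
5 | 1-(2-methyl-1,3-dioxolan-2-yl)-3-nitropropan-2-yl methanesulfonate | CS(=O)(=O)OC(CC1(C)OCCO1)C[N+](=O)[O-] | intermediate (not isolated)
6 | (E)-2-methyl-2-(3-nitroprop-2-en-1-yl)-1,3-dioxolane | CC1(C/C=C/[N+](=O)[O-])OCCO1 | intermediate
7 | cyclopent-2-en-1-one | O=C1C=CCC1 | starting material
8 | isopropenylmagnesium bromide | CC(=C)[Mg]Br | starting material
9 | methacrolein (2-methylprop-2-enal) | CC(=C)C=O | starting material
10 | bromomagnesium (S)-3-(prop-1-en-2-yl)cyclopent-1-en-1-olate | CC(=C)[C@H]1CCC(O[Mg]Br)=C1 | intermediate (not isolated)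
11 | (2S,3S)-2-[(R)-1-hydroxy-2-methylprop-2-en-1-yl]-3-(prop-1-en-2-yl)cyclopentan-1-one (2,3-trans, anti aldol) | CC(=C)[C@H]1CCC(=O)[C@@H]1[C@@H](O)C(C)=C | intermediate
12 | (2S,3S)-2-{(R)-hydroxy[(S)-2-methyloxiran-2-yl]methyl}-3-(prop-1-en-2-yl)cyclopentan-1-one (erythro epoxy alcohol) | CC(=C)[C@H]1CCC(=O)[C@@H]1[C@@H](O)[C@]2(C)CO2 | intermediate
13 | open-chain nitro ether: 12 O-alkylated at the carbinol oxygen by the 1-(2-methyl-1,3-dioxolan-2-yl)-3-nitropropan-2-yl group (ether carbon C9 R; formed as its lithium nitronate, drawn neutral) | CC(=C)[C@H]1CCC(=O)[C@@H]1[C@H]([C@]2(C)CO2)O[C@H](CC3(C)OCCO3)C[N+](=O)[O-] | intermediate (not isolated)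
14 | nitro alcohol: tetrahydropyran O–C2–C1–C11–C10–C9 cis-fused at C1–C11 to the cyclopentane; equatorial: methyloxiranyl on C2, ketal side chain on C9, nitro on C10, C14 on C1; tertiary hydroxyl on C11; isopropenyl on C14 trans to C2 | CC(=C)[C@H]1CC[C@@]2(O)[C@@H]1[C@H]([C@]3(C)CO3)O[C@H](CC4(C)OCCO4)[C@H]2[N+](=O)[O-] | intermediate
15 | amino alcohol: as 14 with an equatorial primary amine on C10 in place of the nitro group | CC(=C)[C@H]1CC[C@@]2(O)[C@@H]1[C@H]([C@]3(C)CO3)O[C@H](CC4(C)OCCO4)[C@H]2N | intermediate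
16 | C10 diazonium ion of 15 | CC(=C)[C@H]1CC[C@@]2(O)[C@@H]1[C@H]([C@]3(C)CO3)O[C@H](CC4(C)OCCO4)[C@H]2[N+]#N | intermediate (not isolated)
17 | cis-fused hexahydroisobenzofuran-4-one (skeleton 1R,2R,9R,10S,14S; C11 ketone; (S)-2-methyloxiranyl on C2 and ketal side chain on C9 cis to each other and to H1/H10; isopropenyl on C14 trans to C2) | CC(=C)[C@H]1CCC(=O)[C@H]2[C@@H]1[C@H]([C@]3(C)CO3)O[C@@H]2CC4(C)OCCO4 | intermediate
18 | Mannich base: 17 with a (dimethylamino)methyl group on C12 (C12 epimers) | CC(=C)[C@H]1CC(CN(C)C)C(=O)[C@H]2[C@@H]1[C@H]([C@]3(C)CO3)O[C@@H]2CC4(C)OCCO4 | intermediate (not isolated)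
19 | trimethylammonium iodide of 18 | CC(=C)[C@H]1CC(C[N+](C)(C)C)C(=O)[C@H]2[C@@H]1[C@H]([C@]3(C)CO3)O[C@@H]2CC4(C)OCCO4.[I-] | intermediate (not isolated)
20 | C12-methylene ketone (exocyclic enone of 17) | CC(=C)[C@H]1CC(=C)C(=O)[C@H]2[C@@H]1[C@H]([C@]3(C)CO3)O[C@@H]2CC4(C)OCCO4 | intermediate
21 | lithium C11–C12 enolate bearing the C12 methyl group | CC(=C)[C@H]1CC(C)=C(O[Li])[C@H]2[C@@H]1[C@H]([C@]3(C)CO3)O[C@@H]2CC4(C)OCCO4 | intermediate (not isolated)
22 | C12-methyl ketone (12S; methyl cis to the C10–C9 bond) | CC(=C)[C@H]1C[C@H](C)C(=O)[C@H]2[C@@H]1[C@H]([C@]3(C)CO3)O[C@@H]2CC4(C)OCCO4 | intermediate (not isolated)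
23 | C11 alcohol (hydroxyl cis to the C12 methyl and to the C10–C9 bond) | CC(=C)[C@H]1C[C@H](C)[C@H](O)[C@H]2[C@@H]1[C@H]([C@]3(C)CO3)O[C@@H]2CC4(C)OCCO4 | intermediate
24 | (R)-2-hydroxyoctanoic acid | OC(=O)[C@H](O)CCCCCC | starting material
25 | tert-butyldimethylsilyl (R)-2-[(tert-butyldimethylsilyl)oxy]octanoate | CC(C)(C)[Si](C)(C)OC(=O)[C@H](O[Si](C)(C)C(C)(C)C)CCCCCC | intermediate (not isolated)
26 | (R)-2-[(tert-butyldimethylsilyl)oxy]octanoic acid | OC(=O)[C@H](O[Si](C)(C)C(C)(C)C)CCCCCC | intermediate
27 | C11 ester of 23 with 26 | CC(=C)[C@H]1C[C@H](C)[C@H](OC(=O)[C@H](O[Si](C)(C)C(C)(C)C)CCCCCC)[C@H]2[C@@H]1[C@H]([C@]3(C)CO3)O[C@@H]2CC4(C)OCCO4 | intermediate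
28 | B-alkyl-9-borabicyclo[3.3.1]nonane from 27 (boron on C16) | C1CCC2CCCC1B2C[C@@H](C)[C@H]3C[C@H](C)[C@H](OC(=O)[C@H](O[Si](C)(C)C(C)(C)C)CCCCCC)[C@H]4[C@@H]3[C@H]([C@]5(C)CO5)O[C@@H]4CC6(C)OCCO6 | intermediate (not isolated)
29 | primary alcohol: 27 with the isopropenyl group converted into (S)-1-hydroxypropan-2-yl (C15 S, C16 hydroxyl) | OC[C@@H](C)[C@H]1C[C@H](C)[C@H](OC(=O)[C@H](O[Si](C)(C)C(C)(C)C)CCCCCC)[C@H]2[C@@H]1[C@H]([C@]3(C)CO3)O[C@@H]2CC4(C)OCCO4 | intermediate
30 | oxepane alcohol: ether C16–O–C3 closed (oxepane trans-fused to the cyclohexane at C1–C14); C3 carries methyl and hydroxymethyl (C4) | OC[C@@]1(C)OC[C@@H](C)[C@H]2C[C@H](C)[C@H](OC(=O)[C@H](O[Si](C)(C)C(C)(C)C)CCCCCC)[C@H]3[C@@H]2[C@H]1O[C@@H]3CC4(C)OCCO4 | intermediate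
31 | C4 aldehyde of 30 | O=C[C@@]1(C)OC[C@@H](C)[C@H]2C[C@H](C)[C@H](OC(=O)[C@H](O[Si](C)(C)C(C)(C)C)CCCCCC)[C@H]3[C@@H]2[C@H]1O[C@@H]3CC4(C)OCCO4 | intermediate
32 | vinylmagnesium bromide | C=C[Mg]Br | starting material
33 | C4 allylic alcohol (vinyl on C4) | C=C[C@H](O)[C@@]1(C)OC[C@@H](C)[C@H]2C[C@H](C)[C@H](OC(=O)[C@H](O[Si](C)(C)C(C)(C)C)CCCCCC)[C@H]3[C@@H]2[C@H]1O[C@@H]3CC4(C)OCCO4 | intermediate
34 | C4 acetate of 33 | C=C[C@H](OC(C)=O)[C@@]1(C)OC[C@@H](C)[C@H]2C[C@H](C)[C@H](OC(=O)[C@H](O[Si](C)(C)C(C)(C)C)CCCCCC)[C@H]3[C@@H]2[C@H]1O[C@@H]3CC4(C)OCCO4 | intermediate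
35 | C7 methyl ketone (2-oxopropyl group on C9) | C=C[C@H](OC(C)=O)[C@@]1(C)OC[C@@H](C)[C@H]2C[C@H](C)[C@H](OC(=O)[C@H](O[Si](C)(C)C(C)(C)C)CCCCCC)[C@H]3[C@@H]2[C@H]1O[C@@H]3CC(C)=O | intermediate
36 | enol triflate (2-triflyloxyprop-2-en-1-yl group on C9) | C=C[C@H](OC(C)=O)[C@@]1(C)OC[C@@H](C)[C@H]2C[C@H](C)[C@H](OC(=O)[C@H](O[Si](C)(C)C(C)(C)C)CCCCCC)[C@H]3[C@@H]2[C@H]1O[C@@H]3CC(=C)OS(=O)(=O)C(F)(F)F | intermediate
37 | B-alkyl-9-borabicyclo[3.3.1]nonane from 36 (boron on C6) | C1CCC2CCCC1B2CC[C@H](OC(C)=O)[C@@]3(C)OC[C@@H](C)[C@H]4C[C@H](C)[C@H](OC(=O)[C@H](O[Si](C)(C)C(C)(C)C)CCCCCC)[C@H]5[C@@H]4[C@H]3O[C@@H]5CC(=C)OS(=O)(=O)C(F)(F)F | intermediate (not isolated)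
38 | silyl-protected tetracycle (target with the side-chain hydroxyl as its tert-butyldimethylsilyl ether) | C=C1CC[C@H](OC(C)=O)[C@@]2(C)OC[C@@H](C)[C@H]3C[C@H](C)[C@H](OC(=O)[C@H](O[Si](C)(C)C(C)(C)C)CCCCCC)[C@H]4[C@@H]3[C@H]2O[C@@H]4C1 | intermediate
39 | target: (1R,2R,3R,4S,9R,10S,11S,12S,14R,15S)-4-acetoxy-11-[(2R)-2-hydroxyoctanoyloxy] tetracycle with the 7(19) exocyclic alkene | C=C1CC[C@H](OC(C)=O)[C@@]2(C)OC[C@@H](C)[C@H]3C[C@H](C)[C@H](OC(=O)[C@H](O)CCCCCC)[C@H]4[C@@H]3[C@H]2O[C@@H]4C1 | target

**Step count and risks**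

Total step count: 20. Longest linear sequence: 17 steps (steps 3–9 and 11–20; the branch through steps 1, 2 and 5 is equally long).

Three steps most likely to fail:

1. Step 5. The lithium aldolate may undergo retro-aldol cleavage, the ketone may enolize so that carbon rather than oxygen attacks the nitroalkene, and the nitroaldol equilibrium may not close the ring. Fallback (ketone masked, C–O and C–C bond formation separated): the route leaves at 12, which is condensed with N,N-dimethylhydrazine (MgSO4, CH2Cl2, rt) to the dimethylhydrazone F1. Its potassium alkoxide (KN(SiMe3)2, 0.2 equiv, THF, −40 °C) adds to 6 to give the nitro ether hydrazone F2. CuCl2 in aqueous THF at pH 7 unmasks the ketone and gives the open-chain nitro ether 13, now isolated, which is cyclized with Et3N in CH2Cl2; the route is rejoined at 14.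

2. Step 7. A diazonium ion that is not held antiperiplanar to the C11–C1 bond (partly axial amine) would ionize with solvent capture, hydride shift or epoxide formation, and the 2-methyloxirane may open under the acidic nitrosation. Fallback (sulfonate semipinacol under basic conditions): the route leaves at 15, which is transaminated with 3,5-di-tert-butyl-1,2-benzoquinone (MeOH, rt; then aq. oxalic acid) to the α-hydroxy ketone F3. NaBH4 (MeOH, −40 °C, axial hydride attack) should give the diol F4 with the secondary hydroxyl equatorial, and MsCl/pyridine sulfonylates only that hydroxyl to give the hydroxy mesylate F5. KOt-Bu in THF/t-BuOH then triggers the same antiperiplanar 1,2-shift; the route is rejoined at 17.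

3. Step 19. Closure of the strained nine-membered ring may be slow, so that protodeboronation, β-hydride elimination or intermolecular coupling take over. Fallback (C6–C7 by chromium-mediated carbonyl addition, then removal of the extra oxygen): the route leaves at 36, which is hydroborated with 9-BBN and oxidized (H2O2, pH 7) to the primary alcohol F6; Dess–Martin oxidation gives the aldehyde F7. CrCl2 with NiCl2 (1 mol %) in DMSO/THF at high dilution (Nozaki–Hiyama–Kishi reaction) closes the ring to the allylic alcohol F8, which is formylated (HCO2H, DCC, DMAP) to the formate F9. Pd(OAc)2/n-Bu3P in refluxing THF should then deliver hydride to the more substituted allyl terminus with loss of CO2 and keep the alkene exocyclic; the route is rejoined at 38.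

Further compounds
F1 | step 5 | N,N-dimethylhydrazone of 12 | CC(=C)[C@H]1CCC(=NN(C)C)[C@@H]1[C@@H](O)[C@]2(C)CO2
F2 | step 5 | N,N-dimethylhydrazone of the open-chain nitro ether 13 | CC(=C)[C@H]1CCC(=NN(C)C)[C@@H]1[C@H]([C@]2(C)CO2)O[C@H](CC3(C)OCCO3)C[N+](=O)[O-]
F3 | step 7 | α-hydroxy ketone (15 with a C10 ketone in place of the amine) | CC(=C)[C@H]1CC[C@@]2(O)[C@@H]1[C@H]([C@]3(C)CO3)O[C@H](CC4(C)OCCO4)C2=O
F4 | step 7 | diol (equatorial secondary hydroxyl on C10, tertiary hydroxyl on C11) | CC(=C)[C@H]1CC[C@@]2(O)[C@@H]1[C@H]([C@]3(C)CO3)O[C@H](CC4(C)OCCO4)[C@H]2O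
F5 | step 7 | hydroxy mesylate (C10 methanesulfonate of F4) | CC(=C)[C@H]1CC[C@@]2(O)[C@@H]1[C@H]([C@]3(C)CO3)O[C@H](CC4(C)OCCO4)[C@H]2OS(C)(=O)=O
F6 | step 19 | primary alcohol (36 with the vinyl group converted into 2-hydroxyethyl, C6 hydroxyl) | OCC[C@H](OC(C)=O)[C@@]1(C)OC[C@@H](C)[C@H]2C[C@H](C)[C@H](OC(=O)[C@H](O[Si](C)(C)C(C)(C)C)CCCCCC)[C@H]3[C@@H]2[C@H]1O[C@@H]3CC(=C)OS(=O)(=O)C(F)(F)F
F7 | step 19 | C6 aldehyde of F6 | O=CC[C@H](OC(C)=O)[C@@]1(C)OC[C@@H](C)[C@H]2C[C@H](C)[C@H](OC(=O)[C@H](O[Si](C)(C)C(C)(C)C)CCCCCC)[C@H]3[C@@H]2[C@H]1O[C@@H]3CC(=C)OS(=O)(=O)C(F)(F)F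
F8 | step 19 | macrocyclic allylic alcohol (38 with a hydroxyl on C6, C6 epimers) | C=C1C(O)C[C@H](OC(C)=O)[C@@]2(C)OC[C@@H](C)[C@H]3C[C@H](C)[C@H](OC(=O)[C@H](O[Si](C)(C)C(C)(C)C)CCCCCC)[C@H]4[C@@H]3[C@H]2O[C@@H]4C1
F9 | step 19 | C6 formate of F8 | C=C1C(OC=O)C[C@H](OC(C)=O)[C@@]2(C)OC[C@@H](C)[C@H]3C[C@H](C)[C@H](OC(=O)[C@H](O[Si](C)(C)C(C)(C)C)CCCCCC)[C@H]4[C@@H]3[C@H]2O[C@@H]4C1
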